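**Retrosynthetic overview**
1. The prenyl ether at O7 is cut last (O–CH2 bond). The 7-oxygen is carried as a benzyl ether through the bromine chemistry, because a prenyl alkene would not survive Br2.
2. The strategy rests on ring C: its O1–C2(aryl)=C3(OH)–C4(=O) array is the enol of a 2-arylchromane-3,4-dione. Breaking O1–C2 and rejoining O1 to C3 reveals a 2-bromo-2-(α-bromobenzyl)benzofuran-3-one, an aurone dibromide (Auwers ring expansion).
3. The dibromide comes from Br2 addition to the Z-aurone. The aurone comes from aldol condensation of 6-hydroxybenzofuran-3(2H)-one with veratraldehyde, followed by O-benzylation.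
4. Ring order: rings A and B are bought, ring A as part of the benzofuranone. The furanone ring is sacrificed, and ring C is the only ring formed, in the key step.

Key step: step 4

Remark: the target is achiral. The dibromide and the two transient intermediates of the key step are racemic and are drawn as single enantiomers.

**Step 1**
Reactants: 1 6-hydroxybenzofuran-3(2H)-one; 2 veratraldehyde
Product: 3 (Z)-2-(3,4-dimethoxybenzylidene)-6-hydroxybenzofuran-3(2H)-one
Conditions: conc. HCl (cat.), AcOH, rt; product collected by filtration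
Reagents that add atoms: veratraldehyde (2), COc1ccc(C=O)cc1OC
Why: Acid-catalysed crossed aldol condensation of the acidic C2 methylene of the coumaranone with a non-enolisable aldehyde, with dehydration to the thermodynamically preferred Z-benzylidene isomer (aryl on the side of the ring oxygen); no stereocentre is formed.

**Step 2**
Reactants: 3 (Z)-2-(3,4-dimethoxybenzylidene)-6-hydroxybenzofuran-3(2H)-one; 4 benzyl bromide
Product: 5 (Z)-6-(benzyloxy)-2-(3,4-dimethoxybenzylidene)benzofuran-3(2H)-one
Conditions: BnBr (1.2 equiv), K2CO3 (1.5 equiv), DMF, rt to 50 °C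
Reagents that add atoms: benzyl bromide (4), BrCc1ccccc1
Why: Williamson ether synthesis in which the 6-phenoxide, a vinylogous carboxylate para to the C3 carbonyl, is the only nucleophile, since the aurone no longer has an enolisable position.

**Step 3**
Reactants: 5 (Z)-6-(benzyloxy)-2-(3,4-dimethoxybenzylidene)benzofuran-3(2H)-one
Product: 6 rac-(2R)-6-(benzyloxy)-2-bromo-2-[(S)-bromo(3,4-dimethoxyphenyl)methyl]benzofuran-3(2H)-one (anti adduct of the Z-aurone)
Conditions: Br2 (1.0 equiv, slow addition), CHCl3, 0 °C, dark; crude product used directly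
Reagents that add atoms: bromine, BrBr
Why: Electrophilic addition of bromine to the exocyclic enone alkene, which is activated by the 3,4-dimethoxyphenyl donor and should be more nucleophilic than either alkoxyarene ring, proceeds through a bromonium ion with anti delivery of bromide to the Z alkene and so sets C2 and the benzylic carbon as the racemic (2R,αS)/(2S,αR) pair, both centres being erased again in step 4.

**Step 4**
Reactants: 6 rac-(2R)-6-(benzyloxy)-2-bromo-2-[(S)-bromo(3,4-dimethoxyphenyl)methyl]benzofuran-3(2H)-one
Product: 9 7-(benzyloxy)-2-(3,4-dimethoxyphenyl)-3-hydroxy-4H-chromen-4-one, via ring-opened bromo diketone 7 (not isolated), via chromane-3,4-dione 8 (not isolated)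
Conditions: aq. KOH (4 equiv), EtOH–H2O, 0 °C to rt; then AcOH
Reagents that add atoms: potassium hydroxide, [K+].[OH-]
Why: The lone pair of O1 expels the C2 bromide to give an oxocarbenium ion that is captured by hydroxide, and the resulting 2-hydroxy hemiketal collapses with cleavage of the old O1–C2 bond to the phenoxide of 7, which carries a 1,2-diketone and a benzylic bromide. This phenoxide then displaces the benzylic bromide in a 6-exo-tet closure that forms the O1–C2 bond of ring C and gives chromanedione 8, whose enolisation towards C2 delivers flavonol 9 with the 3-oxygen derived from hydroxide. The closest known reaction type is the Auwers flavonol synthesis, the conversion of aurone dibromides into 3-hydroxyflavones by aqueous-alcoholic alkali. No stereocentre is created: the two C–Br centres of 6 and the C2 centre of 8 are all lost on enolisation, so the diastereomeric composition of 6 is irrelevant. The step needs six-membered over five-membered reclosure and substitution over loss of HBr or Br2 back to aurone-type products; return of the phenoxide to the diketone carbonyl is reversible, whereas displacement of the bromide, activated by the adjacent carbonyl and the 3,4-dimethoxyphenyl group, is irreversible and drains the equilibrium into ring C. Excess aqueous hydroxide at low temperature is used so that capture of the oxocarbenium ion outruns loss of its neighbouring proton.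

**Step 5**
Reactants: 9 7-(benzyloxy)-2-(3,4-dimethoxyphenyl)-3-hydroxy-4H-chromen-4-one
Product: 10 2-(3,4-dimethoxyphenyl)-3,7-dihydroxy-4H-chromen-4-one
Conditions: H2 (1 atm), 10% Pd/C, THF–MeOH, rt; stopped after uptake of one equivalent
Reagents that add atoms: none
Why: Catalytic hydrogenolysis cleaves the benzylic C–O bond, while the tetrasubstituted C2=C3 bond of the chromone, part of a vinylogous ester, should resist hydrogenation at atmospheric pressure and room temperature.

**Step 6**
Reactants: 10 2-(3,4-dimethoxyphenyl)-3,7-dihydroxy-4H-chromen-4-one; 11 prenyl bromide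
Product: 12 2-(3,4-dimethoxyphenyl)-3-hydroxy-7-[(3-methylbut-2-en-1-yl)oxy]-4H-chromen-4-one (target)
Conditions: prenyl bromide (1.05 equiv), K2CO3 (1.05 equiv), DMF, 0 °C to rt
Reagents that add atoms: prenyl bromide (11), CC(C)=CCBr
Why: Williamson etherification in which one equivalent of base should generate the 7-phenoxide selectively, because the 7-hydroxyl is para-conjugated with the C4 carbonyl and markedly more acidic than the 3-enol that is hydrogen-bonded to C4=O, and this phenoxide attacks the primary allylic bromide by SN2.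

**Compound list**
1 | 6-hydroxybenzofuran-3(2H)-one | O=C1COc2cc(O)ccc21 | starting material
2 | veratraldehyde (3,4-dimethoxybenzaldehyde) | COc1ccc(C=O)cc1OC | starting material
3 | (Z)-2-(3,4-dimethoxybenzylidene)-6-hydroxybenzofuran-3(2H)-one | COc1ccc(/C=C2\Oc3cc(O)ccc3C2=O)cc1OC | intermediate
4 | benzyl bromide | BrCc1ccccc1 | starting material
5 | (Z)-6-(benzyloxy)-2-(3,4-dimethoxybenzylidene)benzofuran-3(2H)-one | COc1ccc(/C=C2\Oc3cc(OCc4ccccc4)ccc3C2=O)cc1OC | intermediate
6 | rac-(2R)-6-(benzyloxy)-2-bromo-2-[(S)-bromo(3,4-dimethoxyphenyl)methyl]benzofuran-3(2H)-one (racemic, one enantiomer drawn) | COc1ccc([C@H](Br)[C@@]2(Br)Oc3cc(OCc4ccccc4)ccc3C2=O)cc1OC | intermediate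
7 | 1-[4-(benzyloxy)-2-hydroxyphenyl]-3-bromo-3-(3,4-dimethoxyphenyl)propane-1,2-dione, present in the flask as its phenoxide (racemic, one enantiomer drawn) | COc1ccc([C@H](Br)C(=O)C(=O)c2ccc(OCc3ccccc3)cc2O)cc1OC | intermediate
8 | 7-(benzyloxy)-2-(3,4-dimethoxyphenyl)chromane-3,4-dione (racemic, one enantiomer drawn) | COc1ccc([C@H]2Oc3cc(OCc4ccccc4)ccc3C(=O)C2=O)cc1OC | intermediate
9 | 7-(benzyloxy)-2-(3,4-dimethoxyphenyl)-3-hydroxy-4H-chromen-4-one | COc1ccc(-c2oc3cc(OCc4ccccc4)ccc3c(=O)c2O)cc1OC | intermediate
10 | 2-(3,4-dimethoxyphenyl)-3,7-dihydroxy-4H-chromen-4-one | COc1ccc(-c2oc3cc(O)ccc3c(=O)c2O)cc1OC | intermediate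
11 | prenyl bromide (1-bromo-3-methylbut-2-ene) | CC(C)=CCBr | starting material
12 | 2-(3,4-dimethoxyphenyl)-3-hydroxy-7-[(3-methylbut-2-en-1-yl)oxy]-4H-chromen-4-one | COc1ccc(-c2oc3cc(OCC=C(C)C)ccc3c(=O)c2O)cc1OC | target

**Total step count:** 6
**Longest linear sequence:** 6 steps (from 1 to 12)

**Steps most likely to fail**

Step 4 (key step). After ionisation of the C2–Br bond, loss of the neighbouring benzylic proton, or loss of bromine from the dibromide, may outrun incorporation of hydroxide. The material would then drain back to aurone-type products instead of ring-expanding. A 6-alkoxy donor para to the C3 carbonyl is the substitution pattern at which this is most to be feared. The fallback is an Algar–Flynn–Oyamada oxidation that sets out from veratraldehyde 2 and returns to the route at 9. Compound 2 is condensed with commercial 1-[4-(benzyloxy)-2-hydroxyphenyl]ethanone F1 (KOH, EtOH, rt, Claisen–Schmidt) to give (E)-1-[4-(benzyloxy)-2-hydroxyphenyl]-3-(3,4-dimethoxyphenyl)prop-2-en-1-one F2. Treatment of F2 with H2O2 and NaOH in MeOH at 0 °C to rt should close ring C oxidatively and give flavonol 9 directly; the absence of a 6'-substituent in the chalcone favours the flavonol over the aurone.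

Step 3. Electrophilic bromination of ring A or of the dimethoxyphenyl ring may compete with addition to the alkene, and the benzylic bromide may ionise on handling. The fallback sets out from 3 and returns at 10. It replaces the donating benzyl ether by an electron-withdrawing sulfonate, which removes ring A as a competitor for bromine. Compound 3 is tosylated (TsCl, Et3N, CH2Cl2, 0 °C) to (Z)-2-(3,4-dimethoxybenzylidene)-3-oxo-2,3-dihydrobenzofuran-6-yl 4-methylbenzenesulfonate F3. Bromine (1.0 equiv, CHCl3, 0 °C) should give rac-(2R)-2-bromo-2-[(S)-bromo(3,4-dimethoxyphenyl)methyl]-3-oxo-2,3-dihydrobenzofuran-6-yl 4-methylbenzenesulfonate F4. Aqueous KOH in EtOH at rt should then effect the same ring expansion to 2-(3,4-dimethoxyphenyl)-3-hydroxy-4-oxo-4H-chromen-7-yl 4-methylbenzenesulfonate F5. Continued heating of F5 with KOH in aqueous EtOH cleaves the sulfonate and gives 10, so the hydrogenolysis is not needed.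

Step 6. Alkylation at the 3-oxygen may compete (poor site selectivity), leading to double alkylation, and C-prenylation at C8 is also possible. The fallback sets out from 9 and returns at 12. It masks the 3-hydroxyl before the benzyl group is removed and alkylates under neutral conditions. Compound 9 is acetylated (Ac2O, pyridine, rt) to 7-(benzyloxy)-2-(3,4-dimethoxyphenyl)-4-oxo-4H-chromen-3-yl acetate F6. Hydrogenolysis (H2, 10% Pd/C, THF–MeOH, rt) gives 2-(3,4-dimethoxyphenyl)-7-hydroxy-4-oxo-4H-chromen-3-yl acetate F7. A Mitsunobu etherification with 3-methylbut-2-en-1-ol (PPh3, DIAD, THF, 0 °C) gives 2-(3,4-dimethoxyphenyl)-7-[(3-methylbut-2-en-1-yl)oxy]-4-oxo-4H-chromen-3-yl acetate F8. Methanolysis of the enol acetate (K2CO3 cat., MeOH, rt) then releases 12.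

**Further compounds**
F1 | step 4 | 1-[4-(benzyloxy)-2-hydroxyphenyl]ethanone | CC(=O)c1ccc(OCc2ccccc2)cc1O
F2 | step 4 | (E)-1-[4-(benzyloxy)-2-hydroxyphenyl]-3-(3,4-dimethoxyphenyl)prop-2-en-1-one | COc1ccc(/C=C/C(=O)c2ccc(OCc3ccccc3)cc2O)cc1OC
F3 | step 3 | (Z)-2-(3,4-dimethoxybenzylidene)-3-oxo-2,3-dihydrobenzofuran-6-yl 4-methylbenzenesulfonate | COc1ccc(/C=C2\Oc3cc(OS(=O)(=O)c4ccc(C)cc4)ccc3C2=O)cc1OC
F4 | step 3 | rac-(2R)-2-bromo-2-[(S)-bromo(3,4-dimethoxyphenyl)methyl]-3-oxo-2,3-dihydrobenzofuran-6-yl 4-methylbenzenesulfonate | COc1ccc([C@H](Br)[C@@]2(Br)Oc3cc(OS(=O)(=O)c4ccc(C)cc4)ccc3C2=O)cc1OC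
F5 | step 3 | 2-(3,4-dimethoxyphenyl)-3-hydroxy-4-oxo-4H-chromen-7-yl 4-methylbenzenesulfonate | COc1ccc(-c2oc3cc(OS(=O)(=O)c4ccc(C)cc4)ccc3c(=O)c2O)cc1OC
F6 | step 6 | 7-(benzyloxy)-2-(3,4-dimethoxyphenyl)-4-oxo-4H-chromen-3-yl acetate | COc1ccc(-c2oc3cc(OCc4ccccc4)ccc3c(=O)c2OC(C)=O)cc1OC
F7 | step 6 | 2-(3,4-dimethoxyphenyl)-7-hydroxy-4-oxo-4H-chromen-3-yl acetate | COc1ccc(-c2oc3cc(O)ccc3c(=O)c2OC(C)=O)cc1OC
F8 | step 6 | 2-(3,4-dimethoxyphenyl)-7-[(3-methylbut-2-en-1-yl)oxy]-4-oxo-4H-chromen-3-yl acetate | COc1ccc(-c2oc3cc(OCC=C(C)C)ccc3c(=O)c2OC(C)=O)cc1OC
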